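**Strategy.** The route rests on cutting the C3=C4 alkene of the pyran ring. This is the only isolated alkene of the molecule, lying between quaternary C2 and arene carbon B3, with O1 on B4. Ring-closing metathesis between a vinyl group on B3 and a 2-methylbut-3-en-2-yl ether on the B4 oxygen closes the six-membered pyran and forms that alkene in one operation, with the position of the oxygen settled beforehand. The precursor is the complete methylene-bridged dimer as its B2,B6-bis(methoxymethyl) ether. It is assembled by three oxygen-directed lithiations of one phloroglucinol ring and a final C-benzylation of butyrylfilicinic acid.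

Key step: step 12

Remarks on the chemistry:
- Ring B is the aromatic ring. B1 carries the bridging CH2, B2 and B6 the phenolic oxygens, B3 the pyran carbon C4, B4 the pyran oxygen O1, and B5 the butanoyl group.
- The target has no stereocentre. The carbinol carbon of 11–14 is formed racemic and is removed by oxidation in step 8, so no stereodescriptor is written.
- The triketone unit is drawn throughout in the enol tautomer of the target SMILES.

**Step 1**
Reactants: 1 phloroglucinol
Product: 3 3,5-bis(methoxymethoxy)phenol, via 5-(methoxymethoxy)benzene-1,3-diol 2 (not isolated)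
Conditions: MOMCl (2.0 equiv), i-Pr2NEt, DMF, 0 °C → rt; chromatography
Reagents that add atoms: chloromethyl methyl ether, COCCl
Why: MOM protection (O-alkylation of a phenoxide by an α-chloro ether) of a symmetric triphenol with two equivalents of reagent should give the bis-ether as the main component of a statistical mixture, separable by chromatography, with the mono- and tris-ethers recyclable.

**Step 2**
Reactants: 3 3,5-bis(methoxymethoxy)phenol; 4 3-chloro-3-methylbut-1-yne
Product: 5 1,3-bis(methoxymethoxy)-5-[(2-methylbut-3-yn-2-yl)oxy]benzene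
Conditions: DBU, CuCl2·2H2O (cat.), MeCN, 0 °C
Reagents that add atoms: none
Why: Copper-catalysed propargylic O-alkylation of a phenol (substitution through a copper acetylide) should give the tertiary aryl propargyl ether on the single unhindered phenol at 0 °C, far below the temperature of propargyl Claisen rearrangement.

**Step 3**
Reactants: 5 1,3-bis(methoxymethoxy)-5-[(2-methylbut-3-yn-2-yl)oxy]benzene
Product: 6 1,3-bis(methoxymethoxy)-5-[(2-methylbut-3-en-2-yl)oxy]benzene
Conditions: H2 (1 atm), Pd/CaCO3 poisoned with Pb(OAc)2, quinoline, EtOAc, rt; product kept below 30 °C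
Reagents that add atoms: none
Why: Lindlar semihydrogenation should stop at the terminal alkene, and placing it before any other alkene and before any organolithium step removes the acidic alkyne hydrogen and a later chemoselectivity problem.

**Step 4**
Reactants: 6 1,3-bis(methoxymethoxy)-5-[(2-methylbut-3-en-2-yl)oxy]benzene
Product: 8 1-[2,6-bis(methoxymethoxy)-4-[(2-methylbut-3-en-2-yl)oxy]phenyl]-N,N-dimethylmethanamine, via aryllithium 7 (not isolated)
Conditions: n-BuLi, THF, −40 → −20 °C; Me2N=CH2+ I− (solid), −78 °C → rt
Reagents that add atoms: N,N-dimethylmethyleneiminium iodide (Eschenmoser's salt), C=[N+](C)C.[I-]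
Why: Directed ortho-metalation should occur at the position flanked by both OMOM groups (cooperative chelation, the bulky tertiary ether shielding the other two sites), and Mannich-type aminomethylation of the aryllithium gives a benzylic amine that is inert to the later organolithium, ylide and oxidation steps.

**Step 5**
Reactants: 8 1-[2,6-bis(methoxymethoxy)-4-[(2-methylbut-3-en-2-yl)oxy]phenyl]-N,N-dimethylmethanamine; 9 butanal
Product: 11 1-[3-[(dimethylamino)methyl]-2,4-bis(methoxymethoxy)-6-[(2-methylbut-3-en-2-yl)oxy]phenyl]butan-1-ol (racemic), via aryllithium 10 (not isolated)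
Conditions: s-BuLi (1.2 equiv), THF, −78 °C; butanal, −78 °C; H2O
Reagents that add atoms: none
Why: OMOM-directed ortho-lithiation at one of the two equivalent remaining ring positions, kept at −78 °C so that the aryllithium does not add to the neighbouring allyl ether, followed by 1,2-addition to the aldehyde should give the benzylic alcohol, whose carbinol stereocentre is formed racemic and erased in step 8.

**Step 6**
Reactants: 11 1-[3-[(dimethylamino)methyl]-2,4-bis(methoxymethoxy)-6-[(2-methylbut-3-en-2-yl)oxy]phenyl]butan-1-ol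
Product: 13 3-[(dimethylamino)methyl]-5-(1-hydroxybutyl)-2,4-bis(methoxymethoxy)-6-[(2-methylbut-3-en-2-yl)oxy]benzaldehyde, via dilithio species 12 (not isolated)
Conditions: s-BuLi (2.3 equiv), THF, −78 °C; DMF, −78 → 0 °C; H2O
Reagents that add atoms: N,N-dimethylformamide, CN(C)C=O
Why: With the hydroxyl carried as its lithium alkoxide, the second equivalent of base should metalate the last ring C–H ortho to OMOM and formylation with DMF gives the aldehyde on work-up; introducing this carbon only now, and as a formyl group, means that no styrene is ever exposed to an alkyllithium.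

**Step 7**
Reactants: 13 3-[(dimethylamino)methyl]-5-(1-hydroxybutyl)-2,4-bis(methoxymethoxy)-6-[(2-methylbut-3-en-2-yl)oxy]benzaldehyde
Product: 14 1-[3-[(dimethylamino)methyl]-5-ethenyl-2,4-bis(methoxymethoxy)-6-[(2-methylbut-3-en-2-yl)oxy]phenyl]butan-1-ol
Conditions: Ph3PCH3Br (3 equiv), KOt-Bu (3 equiv), THF, 0 °C; then 13, 0 °C → rt
Reagents that add atoms: methyltriphenylphosphonium bromide, C[P+](c1ccccc1)(c1ccccc1)c1ccccc1.[Br-]
Why: Wittig methylenation with excess ylide (one equivalent is consumed by the hydroxyl) should convert the hindered, non-enolisable aldehyde into the B3 vinyl group without touching the other functions.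

**Step 8**
Reactants: 14 1-[3-[(dimethylamino)methyl]-5-ethenyl-2,4-bis(methoxymethoxy)-6-[(2-methylbut-3-en-2-yl)oxy]phenyl]butan-1-ol
Product: 15 1-[3-[(dimethylamino)methyl]-5-ethenyl-2,4-bis(methoxymethoxy)-6-[(2-methylbut-3-en-2-yl)oxy]phenyl]butan-1-one
Conditions: Dess–Martin periodinane, pyridine, CH2Cl2, 0 °C → rt
Reagents that add atoms: none
Why: Dess–Martin oxidation of the secondary benzylic alcohol under pyridine buffering should give the aryl ketone while leaving both alkenes, the MOM acetals and the acid-sensitive tertiary allyl ether intact, and it removes the only stereocentre of the route.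

**Step 9**
Reactants: 1 phloroglucinol; 16 butanoyl chloride
Product: 17 1-(2,4,6-trihydroxyphenyl)butan-1-one
Conditions: AlCl3, PhNO2/CH2Cl2, rt → 50 °C; aq. HCl work-up
Reagents that add atoms: none
Why: Friedel–Crafts C-acylation of phloroglucinol should stop at the mono-ketone because the first acyl group deactivates the ring.

**Step 10**
Reactants: 17 1-(2,4,6-trihydroxyphenyl)butan-1-one
Product: 19 butyrylfilicinic acid (2-butanoyl-3,5-dihydroxy-6,6-dimethylcyclohexa-2,4-dien-1-one), via 1-(2,4,6-trihydroxy-3-methylphenyl)butan-1-one 18 (not isolated)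
Conditions: MeI (2.2 equiv), NaOMe, MeOH, 0 °C → rt; acidify; chromatography
Reagents that add atoms: iodomethane, CI
Why: Alkylative dearomatisation by C-methylation of the acylphloroglucinol anion in methanol should put two methyl groups on one ring carbon, the established way to acylfilicinic acids, with over- and under-methylated material removed by chromatography.

**Step 11**
Reactants: 15 1-[3-[(dimethylamino)methyl]-5-ethenyl-2,4-bis(methoxymethoxy)-6-[(2-methylbut-3-en-2-yl)oxy]phenyl]butan-1-one; 19 butyrylfilicinic acid
Product: 21 2-butanoyl-4-{[3-butanoyl-5-ethenyl-2,6-bis(methoxymethoxy)-4-[(2-methylbut-3-en-2-yl)oxy]phenyl]methyl}-3,5-dihydroxy-6,6-dimethylcyclohexa-2,4-dien-1-one, via benzylic chloride 20 (not isolated)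
Conditions: ClCO2Et (1.05 equiv), THF, 0 °C → rt, volatiles removed cold; then added to 19 (1.5 equiv) pretreated with NaH (3.0 equiv) in THF/DMF, 0 °C → rt; aq. NaH2PO4 (pH 5) work-up
Reagents that add atoms: none
Why: Ethyl chloroformate acylates the tertiary amine and chloride displaces the carbamate from the electron-rich benzylic carbon (von Braun-type cleavage), and the resulting chloride, which cannot self-condense because the arene is fully substituted, should alkylate the dianion of 19 at its only ring CH carbon (C-benzylation of a cyclic β-dicarbonyl enolate), any O-benzyl enol ether being expected to reionise and funnel to the C-linked product.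

**Step 12**
Reactants: 21 2-butanoyl-4-{[3-butanoyl-5-ethenyl-2,6-bis(methoxymethoxy)-4-[(2-methylbut-3-en-2-yl)oxy]phenyl]methyl}-3,5-dihydroxy-6,6-dimethylcyclohexa-2,4-dien-1-one
Product: 22 2-butanoyl-4-{[8-butanoyl-5,7-bis(methoxymethoxy)-2,2-dimethyl-2H-chromen-6-yl]methyl}-3,5-dihydroxy-6,6-dimethylcyclohexa-2,4-dien-1-one
Conditions: second-generation Grubbs catalyst RuCl2(=CHPh)(PCy3)(H2IMes) (5 mol%), degassed CH2Cl2 (0.005 M), 40 °C
Reagents that add atoms: none
Why: The benzylidene of the catalyst should exchange first with the B3 vinyl group, since the other terminal alkene sits next to quaternary C2 and initiates slowly; the resulting ruthenium arylidene then undergoes [2+2] cycloaddition with the 2-methylbut-3-en-2-yl alkene and cycloreversion, expelling ethylene and forming C3=C4. The closest known reaction type is ring-closing metathesis of 2-vinylaryl allyl ethers, 1,1-dimethylallyl ethers included, to 2H-chromenes. The pyran is closed in a six-membered mode by joining the two internal carbons of a 1,7-diene held ortho on the arene, so only the cis ring alkene can form. No stereocentre is created. The step needs ring closure to outrun cross-metathesis and alkene migration: the ortho arrangement on a fully substituted arene, the gem-dimethyl group and high dilution favour closure, neither alkene carries an allylic hydrogen, and Claisen rearrangement is shut off because B3, B5 and B1 are all substituted. The enolised triketone is about as acidic as a carboxylic acid, a group this catalyst tolerates, and the medium is kept free of base so that no chelating enolate can bind ruthenium.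

**Step 13**
Reactants: 22 bis(methoxymethyl) ether of the target
Product: 23 2-butanoyl-4-[(8-butanoyl-5,7-dihydroxy-2,2-dimethyl-2H-chromen-6-yl)methyl]-3,5-dihydroxy-6,6-dimethylcyclohexa-2,4-dien-1-one
Conditions: HCl (2 M aq.)/MeOH 1:5, 40 °C
Reagents that add atoms: none
Why: Acid-catalysed acetal exchange with methanol should remove both aryl MOM ethers, while the 2,2-dimethylchromene, the methylene bridge and the enolised triketone are stable to dilute acid at this temperature.

**Compound list**

1 | phloroglucinol (benzene-1,3,5-triol) | Oc1cc(O)cc(O)c1 | starting material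
2 | 5-(methoxymethoxy)benzene-1,3-diol (formed in the flask in step 1) | COCOc1cc(O)cc(O)c1 | intermediate
3 | 3,5-bis(methoxymethoxy)phenol | COCOc1cc(O)cc(OCOC)c1 | intermediate
4 | 3-chloro-3-methylbut-1-yne | CC(C)(Cl)C#C | starting material
5 | 1,3-bis(methoxymethoxy)-5-[(2-methylbut-3-yn-2-yl)oxy]benzene | C#CC(C)(C)Oc1cc(OCOC)cc(OCOC)c1 | intermediate
6 | 1,3-bis(methoxymethoxy)-5-[(2-methylbut-3-en-2-yl)oxy]benzene | C=CC(C)(C)Oc1cc(OCOC)cc(OCOC)c1 | intermediate
7 | [2,6-bis(methoxymethoxy)-4-[(2-methylbut-3-en-2-yl)oxy]phenyl]lithium (formed in the flask in step 4) | [Li]c1c(OCOC)cc(OC(C)(C)C=C)cc1OCOC | intermediate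
8 | 1-[2,6-bis(methoxymethoxy)-4-[(2-methylbut-3-en-2-yl)oxy]phenyl]-N,N-dimethylmethanamine | CN(C)Cc1c(OCOC)cc(OC(C)(C)C=C)cc1OCOC | intermediate
9 | butanal | CCCC=O | starting material
10 | [3-[(dimethylamino)methyl]-2,4-bis(methoxymethoxy)-6-[(2-methylbut-3-en-2-yl)oxy]phenyl]lithium (formed in the flask in step 5) | [Li]c1c(OC(C)(C)C=C)cc(OCOC)c(CN(C)C)c1OCOC | intermediate
11 | 1-[3-[(dimethylamino)methyl]-2,4-bis(methoxymethoxy)-6-[(2-methylbut-3-en-2-yl)oxy]phenyl]butan-1-ol (racemic) | CCCC(O)c1c(OC(C)(C)C=C)cc(OCOC)c(CN(C)C)c1OCOC | intermediate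
12 | lithium 1-[3-[(dimethylamino)methyl]-5-lithio-2,4-bis(methoxymethoxy)-6-[(2-methylbut-3-en-2-yl)oxy]phenyl]butan-1-olate (formed in the flask in step 6) | CCCC(O[Li])c1c(OC(C)(C)C=C)c([Li])c(OCOC)c(CN(C)C)c1OCOC | intermediate
13 | 3-[(dimethylamino)methyl]-5-(1-hydroxybutyl)-2,4-bis(methoxymethoxy)-6-[(2-methylbut-3-en-2-yl)oxy]benzaldehyde (racemic) | CCCC(O)c1c(OC(C)(C)C=C)c(C=O)c(OCOC)c(CN(C)C)c1OCOC | intermediate
14 | 1-[3-[(dimethylamino)methyl]-5-ethenyl-2,4-bis(methoxymethoxy)-6-[(2-methylbut-3-en-2-yl)oxy]phenyl]butan-1-ol (racemic) | CCCC(O)c1c(OC(C)(C)C=C)c(C=C)c(OCOC)c(CN(C)C)c1OCOC | intermediate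
15 | 1-[3-[(dimethylamino)methyl]-5-ethenyl-2,4-bis(methoxymethoxy)-6-[(2-methylbut-3-en-2-yl)oxy]phenyl]butan-1-one | CCCC(=O)c1c(OC(C)(C)C=C)c(C=C)c(OCOC)c(CN(C)C)c1OCOC | intermediate
16 | butanoyl chloride | CCCC(Cl)=O | starting material
17 | 1-(2,4,6-trihydroxyphenyl)butan-1-one | CCCC(=O)c1c(O)cc(O)cc1O | intermediate
18 | 1-(2,4,6-trihydroxy-3-methylphenyl)butan-1-one (formed in the flask in step 10) | CCCC(=O)c1c(O)cc(O)c(C)c1O | intermediate
19 | butyrylfilicinic acid (2-butanoyl-3,5-dihydroxy-6,6-dimethylcyclohexa-2,4-dien-1-one) | CCCC(=O)C1=C(O)C=C(O)C(C)(C)C1=O | intermediate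
20 | 1-[3-(chloromethyl)-5-ethenyl-2,4-bis(methoxymethoxy)-6-[(2-methylbut-3-en-2-yl)oxy]phenyl]butan-1-one (formed in the flask in step 11) | CCCC(=O)c1c(OC(C)(C)C=C)c(C=C)c(OCOC)c(CCl)c1OCOC | intermediate
21 | 2-butanoyl-4-{[3-butanoyl-5-ethenyl-2,6-bis(methoxymethoxy)-4-[(2-methylbut-3-en-2-yl)oxy]phenyl]methyl}-3,5-dihydroxy-6,6-dimethylcyclohexa-2,4-dien-1-one | CCCC(=O)C1=C(O)C(Cc2c(OCOC)c(C=C)c(OC(C)(C)C=C)c(C(=O)CCC)c2OCOC)=C(O)C(C)(C)C1=O | intermediate
22 | bis(methoxymethyl) ether of the target | CCCC(=O)C1=C(O)C(Cc2c(OCOC)c3C=CC(C)(C)Oc3c(C(=O)CCC)c2OCOC)=C(O)C(C)(C)C1=O | intermediate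
23 | 2-butanoyl-4-[(8-butanoyl-5,7-dihydroxy-2,2-dimethyl-2H-chromen-6-yl)methyl]-3,5-dihydroxy-6,6-dimethylcyclohexa-2,4-dien-1-one | CCCC(=O)C1=C(O)C(Cc2c(O)c3c(c(C(=O)CCC)c2O)OC(C)(C)C=C3)=C(O)C(C)(C)C1=O | target

**Totals.** Total step count: 13. Longest linear sequence: 11 steps (steps 1–8, 11, 12, 13). Steps 9 and 10 prepare the filicinic half.

**Steps most likely to fail, with fallbacks**

Step 11 (union of the two halves). What may go wrong: the ambident dienolate is benzylated on oxygen, or the benzylic chloride ionises and decomposes (loss of the tertiary allyl group, or attack by a neighbouring MOM oxygen) before carbon attack. Fallback: starting from 15, the chloride 20 is generated with ethyl chloroformate as before and taken up at once in DMSO with NaHCO3. Kornblum oxidation should then give 3-butanoyl-5-ethenyl-2,6-bis(methoxymethoxy)-4-[(2-methylbut-3-en-2-yl)oxy]benzaldehyde F1. This aldehyde is condensed with 19 under L-proline catalysis in the presence of Hantzsch ester (reductive Knoevenagel alkylation). The benzylidene triketone 2-butanoyl-4-{[3-butanoyl-5-ethenyl-2,6-bis(methoxymethoxy)-4-[(2-methylbut-3-en-2-yl)oxy]phenyl]methylidene}-3-hydroxy-6,6-dimethylcyclohex-2-ene-1,5-dione F2 is reduced in the flask by hydride transfer. Only the carbon-linked product can result, and the route is rejoined at 21.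

Step 6 (last ring metalation). What may go wrong: the lithium alkoxide aggregates and metalation of the last ring C–H stalls, or the aryllithium adds to the alkene of the neighbouring allyl ether. Fallback: starting from 11, the only remaining ring position, activated by three oxygens, is iodinated with N-iodosuccinimide in MeCN at 0 °C. This should give 1-[3-[(dimethylamino)methyl]-5-iodo-2,4-bis(methoxymethoxy)-6-[(2-methylbut-3-en-2-yl)oxy]phenyl]butan-1-ol F3. Iodine–magnesium exchange with i-PrMgCl·LiCl in THF at −20 °C, the first equivalent removing the hydroxyl proton, gives the arylmagnesium alkoxide F4, which does not carbometalate alkenes. DMF then delivers 13.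

Step 12 (ring closure). What may go wrong: the catalyst is tied up by the enolised triketone, or the acidic enol cleaves the tertiary allyl aryl ether before ring closure. Fallback: the order of ring closure and fragment union is exchanged. Starting from 15, protonated with one equivalent of p-toluenesulfonic acid to mask the amine, the same catalyst in CH2Cl2 at 40 °C should close 1-[6-[(dimethylamino)methyl]-5,7-bis(methoxymethoxy)-2,2-dimethyl-2H-chromen-8-yl]butan-1-one F5. Ethyl chloroformate then gives 1-[6-(chloromethyl)-5,7-bis(methoxymethoxy)-2,2-dimethyl-2H-chromen-8-yl]butan-1-one F6. Its reaction with the disodium salt of 19, as in step 11, rejoins the route at 22.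

**Further compounds**

F1 | step 11 | 3-butanoyl-5-ethenyl-2,6-bis(methoxymethoxy)-4-[(2-methylbut-3-en-2-yl)oxy]benzaldehyde | CCCC(=O)c1c(OC(C)(C)C=C)c(C=C)c(OCOC)c(C=O)c1OCOC
F2 | step 11 | 2-butanoyl-4-{[3-butanoyl-5-ethenyl-2,6-bis(methoxymethoxy)-4-[(2-methylbut-3-en-2-yl)oxy]phenyl]methylidene}-3-hydroxy-6,6-dimethylcyclohex-2-ene-1,5-dione (alkene geometry not defined) | CCCC(=O)C1=C(O)C(=Cc2c(OCOC)c(C=C)c(OC(C)(C)C=C)c(C(=O)CCC)c2OCOC)C(=O)C(C)(C)C1=O
F3 | step 6 | 1-[3-[(dimethylamino)methyl]-5-iodo-2,4-bis(methoxymethoxy)-6-[(2-methylbut-3-en-2-yl)oxy]phenyl]butan-1-ol (racemic) | CCCC(O)c1c(OC(C)(C)C=C)c(I)c(OCOC)c(CN(C)C)c1OCOC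
F4 | step 6 | chloromagnesium 1-[5-(chloromagnesio)-3-[(dimethylamino)methyl]-2,4-bis(methoxymethoxy)-6-[(2-methylbut-3-en-2-yl)oxy]phenyl]butan-1-olate | CCCC(O[Mg]Cl)c1c(OC(C)(C)C=C)c([Mg]Cl)c(OCOC)c(CN(C)C)c1OCOC
F5 | step 12 | 1-[6-[(dimethylamino)methyl]-5,7-bis(methoxymethoxy)-2,2-dimethyl-2H-chromen-8-yl]butan-1-one | CCCC(=O)c1c(OCOC)c(CN(C)C)c(OCOC)c2C=CC(C)(C)Oc12
F6 | step 12 | 1-[6-(chloromethyl)-5,7-bis(methoxymethoxy)-2,2-dimethyl-2H-chromen-8-yl]butan-1-one | CCCC(=O)c1c(OCOC)c(CCl)c(OCOC)c2C=CC(C)(C)Oc12
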